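The readings were generated by integration with constants of no real substance.

A one-step world, with substrate falling as product rises, was what the teal run refused me: at 4.00 min substrate stood at 0.2%, yet target and isomer of the product together held 12.2% of the substrate charged.

- teal: substrate 24 mM; reagent 51.7 mM; run made earlier
- flask: substrate 47 mM; reagent 51.7 mM; time 8.0 h

teal run (percent of the substrate charged)

| time / min | isomer of the product / % | target / % | substrate / % |
|---|---|---|---|
| 4.00 | 5.4 | 6.8 | 0.2 |
| 12.0 | 19.3 | 4.8 | 0 |
| 20.0 | 26.8 | 2.4 | 0 |
| 30.0 | 28.1 | 1.7 | 1.4 |
| 50.0 | 31.8 | 1.3 | 0 |

(readings scatter by 0.5 percentage points)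

- share of isomer of the product in isomer of the product plus target at 30 s
- share of isomer of the product in isomer of the product plus target at 8.0 h

So I reckoned with what was left and not with what was made, and took f, the share of target in target plus isomer of the product. On the first rung of the teal run, substrate read 0.2% at 4.00 min, while f stood at 55.7%. On the last rung, at 50.0 min, f had come down to 3.93%, which I took as its floor, the equilibrium fraction of target, though that target reading of 1.3% carries a scatter of 0.5 percentage points. On the rung between, f read 19.9% at 12.0 min, so its excess over the floor halved about every 4.72 min. The flask's 8.0 h is 102 such half-times, and, assuming the floor holds with 47 mM of substrate, I committed to 96.1% isomer in the pair at that time.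

The forecast gave 8% at 30 s and 97% at 8.0 h, a little above my figure, on these grounds: “That suggests a target/isomer equilibrium with about 96–97% isomer.”

The flask gave 5.83% and 95.9%.

    substrate → intermediate A (k = 0.00280 s⁻¹)
    substrate → intermediate B (k = 0.0400 s⁻¹)
    reagent + intermediate B → target (k = 0.0170 L mol⁻¹ s⁻¹)
    intermediate B ⇌ intermediate A (K = 8.20, k = 0.00150 s⁻¹)
    target ⇌ isomer of the product (K = 24.0, k = 0.00550 s⁻¹)
    reagent + target → over-reaction product (k = 0.0160 L mol⁻¹ s⁻¹)

In the flask, the half-life of target by its forward passing into isomer of the product alone was 2.1 min at 8.00 h, shorter than the 8.0 h allowed, and f ended at 4.10%, beside the 3.93% read from the teal run. The neighbour flask with 130 mM of reagent ended with 30.3% of isomer of the product and with more of the substrate charged in over-reaction product, 63.3%, and its f was 3.64%.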